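**Retrosynthetic overview**
- The lactone C3–CH2(ring B) bond is cut first: trans-selective enolate alkylation of an (S)-β-substituted butyrolactone with a ring-B benzyl bromide that carries the silylated (1S,2S)-1,2-diarylpropane-1,3-diol. Desilylation and debenzylation come last.
- The diol C1–C2 bond comes from an auxiliary-controlled anti-aldol of a ring-B arylacetyl imide with O-benzylvanillin. The arylacetate is made by palladium-catalysed zinc enolate arylation of benzylated methyl 5-bromovanillate.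
- The lactone C4–CH2Ar bond comes from Evans alkylation of a pent-4-enoyl imide with the dihydrobenzofuran C5 benzyl bromide. The lactone ring follows by reduction, alkene cleavage and lactol oxidation.
- The strategy rests on the dihydrobenzofuran ring O1–C2–C3–C3a–C7a. C2 is a benzylic ether carbon (bonded to O1 and the guaiacyl ring) and C3 carries a carboxyl-level carbon (CH2OH) on arene carbon C3a. The C2–C3 bond is therefore made by insertion of an aryl diazoacetate rhodium carbene into an ArO–CH2–Ar hydrogen.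
- Ring order: the furan ring of the dihydrobenzofuran first (step 7), the butyrolactone ring second (steps 15–16). All benzene rings are bought.

Key step: step 7

Remark on the chemistry: the sense of asymmetric induction in steps 7 and 21 is assigned from the accepted models for simpler 2-benzyloxyaryl diazoacetates and N-acyl oxazolidinones; the mirror-image catalyst and auxiliary are equally available.

Abbreviations in names: Bn = benzyl; TBS = tert-butyldimethylsilyl; TBDPS = tert-butyldiphenylsilyl; ArF = (2R,3S)-2-(4-benzyloxy-3-methoxyphenyl)-3-[(TBDPS-oxy)methyl]-7-methoxy-2,3-dihydro-1-benzofuran-5-yl.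

**Route**

Step 1
Reactants: 1 4-benzyloxy-3-methoxybenzyl alcohol
Product: 2 4-benzyloxy-3-methoxybenzyl bromide
Conditions: PBr3, Et2O, 0 °C
Reagents that add atoms: phosphorus tribromide, BrP(Br)Br
Why: Bromination of an electron-rich primary benzylic alcohol through its phosphite ester (SN2 by bromide) is routine and leaves the aryl benzyl ether alone.

Step 2
Reactants: 3 5-bromovanillin; 2 4-benzyloxy-3-methoxybenzyl bromide
Product: 4 3-bromo-4-[(4-benzyloxy-3-methoxybenzyl)oxy]-5-methoxybenzaldehyde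
Conditions: K2CO3, DMF, 50 °C
Reagents that add atoms: none
Why: Williamson ether synthesis, in which the acidic para-formyl phenoxide displaces the reactive benzylic bromide.

Step 3
Reactants: 4 3-bromo-4-[(4-benzyloxy-3-methoxybenzyl)oxy]-5-methoxybenzaldehyde
Product: 5 {3-bromo-4-[(4-benzyloxy-3-methoxybenzyl)oxy]-5-methoxyphenyl}methanol
Conditions: NaBH4, MeOH/THF, 0 °C
Reagents that add atoms: none
Why: Borohydride reduction of the aryl aldehyde removes the only group that would react with a zinc enolate.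

Step 4
Reactants: 5 {3-bromo-4-[(4-benzyloxy-3-methoxybenzyl)oxy]-5-methoxyphenyl}methanol
Product: 6 TBS ether of 5, {3-bromo-4-[(4-benzyloxy-3-methoxybenzyl)oxy]-5-methoxybenzyl}oxy(tert-butyl)dimethylsilane
Conditions: TBSCl, imidazole, DMF, rt
Reagents that add atoms: tert-butyldimethylsilyl chloride, CC(C)(C)[Si](C)(C)Cl
Why: Silylation of the primary alcohol removes the O–H bond that a rhodium carbene would otherwise attack.

Step 5
Reactants: 6 TBS ether of 5; 7 methyl bromoacetate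
Product: 9 methyl 2-{2-[(4-benzyloxy-3-methoxybenzyl)oxy]-3-methoxy-5-[(TBS-oxy)methyl]phenyl}acetate, via Reformatsky reagent 8 (not isolated)
Conditions: Zn dust, THF, rt (7 to 8); then 6, Pd(dba)2 (cat.), XPhos (cat.), THF, 60 °C
Reagents that add atoms: none
Why: Negishi-type α-arylation of an ester zinc enolate, in which zerovalent palladium inserts into the hindered aryl–bromine bond, transmetalates with the Reformatsky reagent and eliminates reductively, the weakly basic zinc enolate sparing the silyl and benzylic ethers.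

Step 6
Reactants: 9 methyl 2-{2-[(4-benzyloxy-3-methoxybenzyl)oxy]-3-methoxy-5-[(TBS-oxy)methyl]phenyl}acetate
Product: 10 methyl 2-diazo-2-{2-[(4-benzyloxy-3-methoxybenzyl)oxy]-3-methoxy-5-[(TBS-oxy)methyl]phenyl}acetate
Conditions: 4-acetamidobenzenesulfonyl azide, DBU, MeCN, 0 °C to rt
Reagents that add atoms: 4-acetamidobenzenesulfonyl azide, CC(=O)Nc1ccc(cc1)S(=O)(=O)N=[N+]=[N-]
Why: Regitz-type diazo transfer to the benzylic ester enolate is the standard entry to aryl diazoacetates.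

Step 7
Reactants: 10 methyl 2-diazo-2-{2-[(4-benzyloxy-3-methoxybenzyl)oxy]-3-methoxy-5-[(TBS-oxy)methyl]phenyl}acetate
Product: 12 methyl (2R,3R)-trans-2-(4-benzyloxy-3-methoxyphenyl)-7-methoxy-5-[(TBS-oxy)methyl]-2,3-dihydro-1-benzofuran-3-carboxylate, via cis ester 11 (not isolated)
Conditions: Rh2(S-PTTL)4, dirhodium tetrakis[N-phthaloyl-(S)-tert-leucinate] (1 mol%), toluene, −60 °C, slow addition of 10; then DBU, warm to 50 °C
Reagents that add atoms: none
Why: Rh2(S-PTTL)4 should expel dinitrogen from 10 and give a donor–acceptor rhodium carbene that inserts into a hydrogen of the ArO–CH2–Ar group through a concerted, hydride-shift-like three-centre transition state; the closest known reaction type is the chiral dirhodium tetracarboxylate-catalysed intramolecular C–H insertion of 2-benzyloxyphenyl diazoacetates to cis-2-aryl-2,3-dihydrobenzofuran-3-carboxylates. The furan ring O1–C2–C3–C3a–C7a closes by 1,5 C–H insertion, the new C2–C3 bond being the only skeletal bond formed. C2 is set by the catalyst: the phthalimido tert-leucinate ligands let only one of the two enantiotopic benzylic hydrogens reach the carbene carbon, and the S ligand is expected to give 2R. C3 is formed cis under kinetic control (11) and is then moved to trans by DBU through the ester enolate, the fixed 2-aryl group deciding the thermodynamic outcome while C2, which has no acidic hydrogen, stays as set. The step needs site selectivity for the proximal benzylic ether hydrogen over the distal benzyl ether, silyloxymethyl and methoxy hydrogens, and the 1,5-relationship together with activation by both the ether oxygen and the electron-rich aryl ring secures it, the low temperature keeping carbene dimerisation and arene addition down.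

Step 8
Reactants: 12 methyl (2R,3R)-trans-2-(4-benzyloxy-3-methoxyphenyl)-7-methoxy-5-[(TBS-oxy)methyl]-2,3-dihydro-1-benzofuran-3-carboxylate
Product: 13 [(2R,3S)-2-(4-benzyloxy-3-methoxyphenyl)-7-methoxy-5-[(TBS-oxy)methyl]-2,3-dihydro-1-benzofuran-3-yl]methanol
Conditions: LiBH4, THF, 0 °C to rt
Reagents that add atoms: none
Why: Hydride reduction of the activated α-aryl ester gives the primary alcohol with a weakly basic reagent, so that C3 is not epimerised and the furan is not opened by β-elimination (the descriptor changes to 3S only through the priority rules).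

Step 9
Reactants: 13 [(2R,3S)-2-(4-benzyloxy-3-methoxyphenyl)-7-methoxy-5-[(TBS-oxy)methyl]-2,3-dihydro-1-benzofuran-3-yl]methanol
Product: 14 (2R,3S)-2-(4-benzyloxy-3-methoxyphenyl)-3-[(TBDPS-oxy)methyl]-7-methoxy-5-[(TBS-oxy)methyl]-2,3-dihydro-1-benzofuran
Conditions: TBDPSCl, imidazole, DMF, rt
Reagents that add atoms: tert-butyl(chloro)diphenylsilane, CC(C)(C)[Si](Cl)(c1ccccc1)c1ccccc1
Why: Silylation with the more acid-stable TBDPS group makes the two primary silyl ethers distinguishable.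

Step 10
Reactants: 14 (2R,3S)-2-(4-benzyloxy-3-methoxyphenyl)-3-[(TBDPS-oxy)methyl]-7-methoxy-5-[(TBS-oxy)methyl]-2,3-dihydro-1-benzofuran
Product: 15 ArF-methanol, {(2R,3S)-2-(4-benzyloxy-3-methoxyphenyl)-3-[(TBDPS-oxy)methyl]-7-methoxy-2,3-dihydro-1-benzofuran-5-yl}methanol
Conditions: camphorsulfonic acid (cat.), MeOH/CH2Cl2, 0 °C
Reagents that add atoms: none
Why: Acid-catalysed methanolysis cleaves a primary TBS ether far faster than a TBDPS ether, and the conditions are too mild to ionise the furan C2–O bond.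

Step 11
Reactants: 15 ArF-methanol
Product: 16 ArF-methyl bromide, (2R,3S)-5-(bromomethyl)-2-(4-benzyloxy-3-methoxyphenyl)-3-[(TBDPS-oxy)methyl]-7-methoxy-2,3-dihydro-1-benzofuran
Conditions: CBr4, PPh3, CH2Cl2, 0 °C, used crude
Reagents that add atoms: carbon tetrabromide, BrC(Br)(Br)Br
Why: The Appel reaction turns the benzylic alcohol into the bromide under neutral conditions that silyl and benzyl ethers tolerate.

Step 12
Reactants: 17 (S)-4-benzyl-1,3-oxazolidin-2-one; 18 pent-4-enoyl chloride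
Product: 19 (S)-4-benzyl-3-(pent-4-enoyl)-1,3-oxazolidin-2-one
Conditions: Et3N, DMAP (cat.), CH2Cl2, 0 °C to rt
Reagents that add atoms: none
Why: DMAP-catalysed N-acylation of the oxazolidinone by the acid chloride is a standard way to load the Evans auxiliary.

Step 13
Reactants: 19 (S)-4-benzyl-3-(pent-4-enoyl)-1,3-oxazolidin-2-one; 16 ArF-methyl bromide
Product: 21 (4S)-4-benzyl-3-[(2R)-2-(ArF-methyl)pent-4-enoyl]-1,3-oxazolidin-2-one, via sodium enolate 20 (not isolated)
Conditions: NaN(SiMe3)2, THF, −78 °C; then 16, −78 to −40 °C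
Reagents that add atoms: none
Why: Evans alkylation, in which the chelated sodium (Z)-enolate is attacked by the benzylic bromide on the face away from the C4 benzyl group of the auxiliary, which sets the new centre as 2R.

Step 14
Reactants: 21 (4S)-4-benzyl-3-[(2R)-2-(ArF-methyl)pent-4-enoyl]-1,3-oxazolidin-2-one
Product: 22 (2R)-2-(ArF-methyl)pent-4-en-1-ol
Conditions: LiBH4, MeOH (1 equiv), THF, 0 °C
Reagents that add atoms: none
Why: Reductive cleavage of the imide at the exocyclic carbonyl releases the primary alcohol and the auxiliary without touching the new stereocentre.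

Step 15
Reactants: 22 (2R)-2-(ArF-methyl)pent-4-en-1-ol
Product: 25 (4S)-4-(ArF-methyl)oxolan-2-ol (anomer mixture), via triol 23 (not isolated), via hydroxy aldehyde 24 (not isolated)
Conditions: OsO4 (cat.), NaIO4, 2,6-lutidine, dioxane/H2O, rt
Reagents that add atoms: osmium tetroxide, O=[Os](=O)(=O)=O; sodium periodate, [Na+].[O-]I(=O)(=O)=O
Why: Lemieux–Johnson cleavage, in which the terminal alkene is dihydroxylated and cleaved to the aldehyde, which closes on the primary hydroxyl to the five-membered lactol while the electron-rich arenes are untouched.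

Step 16
Reactants: 25 (4S)-4-(ArF-methyl)oxolan-2-ol
Product: 26 (4S)-4-(ArF-methyl)oxolan-2-one
Conditions: TEMPO (cat.), PhI(OAc)2, CH2Cl2, rt
Reagents that add atoms: none
Why: Oxoammonium oxidation of the lactol hemiacetal gives the γ-butyrolactone, and the stereocentre, which is not α to the carbonyl, cannot epimerise.

Step 17
Reactants: 27 methyl 3-bromo-4-hydroxy-5-methoxybenzoate
Product: 28 methyl 4-benzyloxy-3-bromo-5-methoxybenzoate
Conditions: BnBr, K2CO3, DMF, rt
Reagents that add atoms: benzyl bromide, BrCc1ccccc1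
Why: Williamson benzylation of the acidic phenol.

Step 18
Reactants: 28 methyl 4-benzyloxy-3-bromo-5-methoxybenzoate; 29 tert-butyl bromoacetate
Product: 31 methyl 4-benzyloxy-3-(2-tert-butoxy-2-oxoethyl)-5-methoxybenzoate, via Reformatsky reagent 30 (not isolated)
Conditions: Zn dust, THF, rt (29 to 30); then 28, Pd(dba)2 (cat.), XPhos (cat.), THF, 60 °C
Reagents that add atoms: none
Why: The same Negishi-type zinc enolate arylation as in step 5, with a tert-butyl ester so that the new acetate can later be told apart from the methyl benzoate.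

Step 19
Reactants: 31 methyl 4-benzyloxy-3-(2-tert-butoxy-2-oxoethyl)-5-methoxybenzoate
Product: 32 [2-benzyloxy-3-methoxy-5-(methoxycarbonyl)phenyl]acetic acid
Conditions: CF3CO2H, CH2Cl2, 0 °C to rt
Reagents that add atoms: none
Why: Acidolysis of the tert-butyl ester (loss of 2-methylpropene) leaves the methyl ester and the benzyl ether on the deactivated ring intact.

Step 20
Reactants: 32 [2-benzyloxy-3-methoxy-5-(methoxycarbonyl)phenyl]acetic acid; 17 (S)-4-benzyl-1,3-oxazolidin-2-one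
Product: 34 methyl 4-benzyloxy-3-{2-[(4S)-4-benzyl-2-oxo-1,3-oxazolidin-3-yl]-2-oxoethyl}-5-methoxybenzoate, via mixed pivalic anhydride 33 (not isolated)
Conditions: Me3CCOCl, Et3N, THF, −20 °C; then LiCl, 17, rt
Reagents that add atoms: none
Why: Mixed-anhydride acylation of the oxazolidinone with lithium chloride activation is the usual one-flask way to N-arylacetyl imides.

Step 21
Reactants: 34 methyl 4-benzyloxy-3-{2-[(4S)-4-benzyl-2-oxo-1,3-oxazolidin-3-yl]-2-oxoethyl}-5-methoxybenzoate; 35 4-benzyloxy-3-methoxybenzaldehyde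
Product: 37 (4S)-4-benzyl-3-[(2R,3S)-3-(4-benzyloxy-3-methoxyphenyl)-2-(2-benzyloxy-3-methoxy-5-methoxycarbonylphenyl)-3-hydroxypropanoyl]-1,3-oxazolidin-2-one, via trimethylsilyl ether 36 (not isolated)
Conditions: MgCl2 (cat.), Et3N, Me3SiCl, EtOAc, rt; then citric acid, MeOH, rt
Reagents that add atoms: none
Why: Magnesium halide-catalysed direct anti-aldol of an N-acyl oxazolidinone, in which the magnesium-chelated (Z)-enolate adds to the aromatic aldehyde through a boat-like transition state on the face away from the auxiliary benzyl group, so that the (4S)-auxiliary should give the (2R,3S) anti adduct, silylation of the aldolate turning the catalyst over.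

Step 22
Reactants: 37 anti-aldol adduct
Product: 38 methyl 4-benzyloxy-3-[(1S,2S)-1-(4-benzyloxy-3-methoxyphenyl)-1,3-dihydroxypropan-2-yl]-5-methoxybenzoate
Conditions: NaBH4, THF/H2O, 0 °C to rt
Reagents that add atoms: none
Why: Borohydride reduction of the activated imide carbonyl removes the auxiliary and gives the 1,3-diol, while the methyl benzoate is not reduced by this reagent.

Step 23
Reactants: 38 methyl 4-benzyloxy-3-[(1S,2S)-1-(4-benzyloxy-3-methoxyphenyl)-1,3-dihydroxypropan-2-yl]-5-methoxybenzoate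
Product: 39 methyl 4-benzyloxy-3-[(1S,2S)-1-(4-benzyloxy-3-methoxyphenyl)-1,3-bis(TBS-oxy)propan-2-yl]-5-methoxybenzoate
Conditions: TBSOTf, 2,6-lutidine, CH2Cl2, −78 to 0 °C
Reagents that add atoms: tert-butyldimethylsilyl trifluoromethanesulfonate, CC(C)(C)[Si](C)(C)OS(=O)(=O)C(F)(F)F
Why: The silyl triflate silylates the primary and the hindered benzylic hydroxyl under buffered conditions that do not ionise the benzylic carbinol.

Step 24
Reactants: 39 bis-TBS ether
Product: 40 {4-benzyloxy-3-[(1S,2S)-1-(4-benzyloxy-3-methoxyphenyl)-1,3-bis(TBS-oxy)propan-2-yl]-5-methoxyphenyl}methanol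
Conditions: i-Bu2AlH, CH2Cl2, −78 °C
Reagents that add atoms: none
Why: Aluminium hydride reduction of the methyl benzoate gives the benzylic alcohol, with no silyl group to differentiate.

Step 25
Reactants: 40 benzylic alcohol
Product: 41 4-benzyloxy-3-[(1S,2S)-1-(4-benzyloxy-3-methoxyphenyl)-1,3-bis(TBS-oxy)propan-2-yl]-5-methoxybenzyl bromide
Conditions: CBr4, PPh3, CH2Cl2, 0 °C, used crude
Reagents that add atoms: carbon tetrabromide, BrC(Br)(Br)Br
Why: Appel reaction of the primary benzylic alcohol, as in step 11.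

Step 26
Reactants: 26 (4S)-4-(ArF-methyl)oxolan-2-one; 41 ring-B benzyl bromide
Product: 43 (3S,4S)-3-{4-benzyloxy-3-[(1S,2S)-1-(4-benzyloxy-3-methoxyphenyl)-1,3-bis(TBS-oxy)propan-2-yl]-5-methoxybenzyl}-4-(ArF-methyl)oxolan-2-one, via lithium enolate 42 (not isolated)
Conditions: LiN(SiMe3)2, THF, −78 °C; then 41, DMPU, −78 to −30 °C
Reagents that add atoms: none
Why: Alkylation of a β-substituted γ-butyrolactone enolate takes place anti to the β-substituent, the classical route to trans-dibenzylbutyrolactones, so C3 is set as S, trans to C4.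

Step 27
Reactants: 43 fully protected lactone
Product: 44 (3S,4S)-3-{4-benzyloxy-3-[(1S,2S)-1-(4-benzyloxy-3-methoxyphenyl)-1,3-dihydroxypropan-2-yl]-5-methoxybenzyl}-4-{[(2R,3S)-2-(4-benzyloxy-3-methoxyphenyl)-3-(hydroxymethyl)-7-methoxy-2,3-dihydro-1-benzofuran-5-yl]methyl}oxolan-2-one
Conditions: HF·pyridine, pyridine, THF, 0 °C to rt
Reagents that add atoms: none
Why: Buffered fluoride desilylation removes the two TBS ethers and the TBDPS ether without base, so the lactone is neither opened nor epimerised.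

Step 28
Reactants: 44 tris-benzyl ether
Product: 45 CNP0186558.3, (3S,4S)-3-{3-[(1S,2S)-1,3-dihydroxy-1-(4-hydroxy-3-methoxyphenyl)propan-2-yl]-4-hydroxy-5-methoxybenzyl}-4-{[(2R,3S)-2-(4-hydroxy-3-methoxyphenyl)-3-(hydroxymethyl)-7-methoxy-2,3-dihydro-1-benzofuran-5-yl]methyl}oxolan-2-one
Conditions: H2 (1 atm), 10% Pd/C, EtOAc/EtOH, rt, stopped at full debenzylation
Reagents that add atoms: none
Why: Hydrogenolysis of aryl benzyl ethers on palladium is much faster under neutral conditions than cleavage of the furan C2–O bond or of the benzylic hydroxyl.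

**Compound list**
1 | 4-benzyloxy-3-methoxybenzyl alcohol | COc1cc(CO)ccc1OCc1ccccc1 | starting material
2 | 4-benzyloxy-3-methoxybenzyl bromide | COc1cc(CBr)ccc1OCc1ccccc1 | intermediate
3 | 5-bromovanillin | COc1cc(C=O)cc(Br)c1O | starting material
4 | 3-bromo-4-[(4-benzyloxy-3-methoxybenzyl)oxy]-5-methoxybenzaldehyde | COc1cc(C=O)cc(Br)c1OCc1ccc(OCc2ccccc2)c(OC)c1 | intermediate
5 | {3-bromo-4-[(4-benzyloxy-3-methoxybenzyl)oxy]-5-methoxyphenyl}methanol | COc1cc(CO)cc(Br)c1OCc1ccc(OCc2ccccc2)c(OC)c1 | intermediate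
6 | TBS ether of 5 | COc1cc(CO[Si](C)(C)C(C)(C)C)cc(Br)c1OCc1ccc(OCc2ccccc2)c(OC)c1 | intermediate
7 | methyl bromoacetate | COC(=O)CBr | starting material
8 | bromo(2-methoxy-2-oxoethyl)zinc (not isolated) | COC(=O)C[Zn]Br | intermediate
9 | methyl 2-{2-[(4-benzyloxy-3-methoxybenzyl)oxy]-3-methoxy-5-[(TBS-oxy)methyl]phenyl}acetate | COC(=O)Cc1cc(CO[Si](C)(C)C(C)(C)C)cc(OC)c1OCc1ccc(OCc2ccccc2)c(OC)c1 | intermediate
10 | methyl 2-diazo-2-{2-[(4-benzyloxy-3-methoxybenzyl)oxy]-3-methoxy-5-[(TBS-oxy)methyl]phenyl}acetate | COC(=O)C(=[N+]=[N-])c1cc(CO[Si](C)(C)C(C)(C)C)cc(OC)c1OCc1ccc(OCc2ccccc2)c(OC)c1 | intermediate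
11 | methyl (2R,3S)-cis-2-(4-benzyloxy-3-methoxyphenyl)-7-methoxy-5-[(TBS-oxy)methyl]-2,3-dihydro-1-benzofuran-3-carboxylate (not isolated) | CC(C)(C)[Si](C)(C)OCc1cc(OC)c2c(c1)[C@H](C(=O)OC)[C@H](c1ccc(OCc3ccccc3)c(OC)c1)O2 | intermediate
12 | methyl (2R,3R)-trans-2-(4-benzyloxy-3-methoxyphenyl)-7-methoxy-5-[(TBS-oxy)methyl]-2,3-dihydro-1-benzofuran-3-carboxylate | CC(C)(C)[Si](C)(C)OCc1cc(OC)c2c(c1)[C@@H](C(=O)OC)[C@H](c1ccc(OCc3ccccc3)c(OC)c1)O2 | intermediate
13 | [(2R,3S)-2-(4-benzyloxy-3-methoxyphenyl)-7-methoxy-5-[(TBS-oxy)methyl]-2,3-dihydro-1-benzofuran-3-yl]methanol | CC(C)(C)[Si](C)(C)OCc1cc(OC)c2c(c1)[C@@H](CO)[C@H](c1ccc(OCc3ccccc3)c(OC)c1)O2 | intermediate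
14 | (2R,3S)-2-(4-benzyloxy-3-methoxyphenyl)-3-[(TBDPS-oxy)methyl]-7-methoxy-5-[(TBS-oxy)methyl]-2,3-dihydro-1-benzofuran | CC(C)(C)[Si](C)(C)OCc1cc(OC)c2c(c1)[C@@H](CO[Si](c1ccccc1)(c1ccccc1)C(C)(C)C)[C@H](c1ccc(OCc3ccccc3)c(OC)c1)O2 | intermediate
15 | ArF-methanol | OCc1cc(OC)c2c(c1)[C@@H](CO[Si](c1ccccc1)(c1ccccc1)C(C)(C)C)[C@H](c1ccc(OCc3ccccc3)c(OC)c1)O2 | intermediate
16 | ArF-methyl bromide | BrCc1cc(OC)c2c(c1)[C@@H](CO[Si](c1ccccc1)(c1ccccc1)C(C)(C)C)[C@H](c1ccc(OCc3ccccc3)c(OC)c1)O2 | intermediate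
17 | (S)-4-benzyl-1,3-oxazolidin-2-one | O=C1OC[C@H](Cc2ccccc2)N1 | starting material
18 | pent-4-enoyl chloride | C=CCCC(Cl)=O | starting material
19 | (S)-4-benzyl-3-(pent-4-enoyl)-1,3-oxazolidin-2-one | C=CCCC(=O)N1C(=O)OC[C@@H]1Cc1ccccc1 | intermediate
20 | sodium (Z)-enolate of 19 (not isolated) | C=CC/C=C(\[O-])N1C(=O)OC[C@@H]1Cc1ccccc1.[Na+] | intermediate
21 | (4S)-4-benzyl-3-[(2R)-2-(ArF-methyl)pent-4-enoyl]-1,3-oxazolidin-2-one | C=CC[C@H](Cc1cc(OC)c2c(c1)[C@@H](CO[Si](c1ccccc1)(c1ccccc1)C(C)(C)C)[C@H](c1ccc(OCc3ccccc3)c(OC)c1)O2)C(=O)N1C(=O)OC[C@@H]1Cc1ccccc1 | intermediate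
22 | (2R)-2-(ArF-methyl)pent-4-en-1-ol | C=CC[C@H](Cc1cc(OC)c2c(c1)[C@@H](CO[Si](c1ccccc1)(c1ccccc1)C(C)(C)C)[C@H](c1ccc(OCc3ccccc3)c(OC)c1)O2)CO | intermediate
23 | (4S)-4-(ArF-methyl)pentane-1,2,5-triol, both C2 epimers (not isolated) | OCC(O)C[C@H](Cc1cc(OC)c2c(c1)[C@@H](CO[Si](c1ccccc1)(c1ccccc1)C(C)(C)C)[C@H](c1ccc(OCc3ccccc3)c(OC)c1)O2)CO | intermediate
24 | (3S)-4-hydroxy-3-(ArF-methyl)butanal (not isolated) | O=CC[C@H](Cc1cc(OC)c2c(c1)[C@@H](CO[Si](c1ccccc1)(c1ccccc1)C(C)(C)C)[C@H](c1ccc(OCc3ccccc3)c(OC)c1)O2)CO | intermediate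
25 | (4S)-4-(ArF-methyl)oxolan-2-ol, anomer mixture | OC1C[C@H](Cc2cc(OC)c3c(c2)[C@@H](CO[Si](c2ccccc2)(c2ccccc2)C(C)(C)C)[C@H](c2ccc(OCc4ccccc4)c(OC)c2)O3)CO1 | intermediate
26 | (4S)-4-(ArF-methyl)oxolan-2-one | O=C1C[C@H](Cc2cc(OC)c3c(c2)[C@@H](CO[Si](c2ccccc2)(c2ccccc2)C(C)(C)C)[C@H](c2ccc(OCc4ccccc4)c(OC)c2)O3)CO1 | intermediate
27 | methyl 3-bromo-4-hydroxy-5-methoxybenzoate | COC(=O)c1cc(Br)c(O)c(OC)c1 | starting material
28 | methyl 4-benzyloxy-3-bromo-5-methoxybenzoate | COC(=O)c1cc(Br)c(OCc2ccccc2)c(OC)c1 | intermediate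
29 | tert-butyl bromoacetate | CC(C)(C)OC(=O)CBr | starting material
30 | bromo(2-tert-butoxy-2-oxoethyl)zinc (not isolated) | CC(C)(C)OC(=O)C[Zn]Br | intermediate
31 | methyl 4-benzyloxy-3-(2-tert-butoxy-2-oxoethyl)-5-methoxybenzoate | COC(=O)c1cc(CC(=O)OC(C)(C)C)c(OCc2ccccc2)c(OC)c1 | intermediate
32 | [2-benzyloxy-3-methoxy-5-(methoxycarbonyl)phenyl]acetic acid | COC(=O)c1cc(CC(O)=O)c(OCc2ccccc2)c(OC)c1 | intermediate
33 | mixed anhydride of 32 with pivalic acid (not isolated) | COC(=O)c1cc(CC(=O)OC(=O)C(C)(C)C)c(OCc2ccccc2)c(OC)c1 | intermediate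
34 | methyl 4-benzyloxy-3-{2-[(4S)-4-benzyl-2-oxo-1,3-oxazolidin-3-yl]-2-oxoethyl}-5-methoxybenzoate | COC(=O)c1cc(CC(=O)N2C(=O)OC[C@@H]2Cc2ccccc2)c(OCc2ccccc2)c(OC)c1 | intermediate
35 | 4-benzyloxy-3-methoxybenzaldehyde | COc1cc(C=O)ccc1OCc1ccccc1 | starting material
36 | O-trimethylsilyl ether of 37 (not isolated) | COc1cc([C@@H](O[Si](C)(C)C)[C@H](C(=O)N2C(=O)OC[C@@H]2Cc2ccccc2)c2cc(C(=O)OC)cc(OC)c2OCc2ccccc2)ccc1OCc1ccccc1 | intermediate
37 | (4S)-4-benzyl-3-[(2R,3S)-3-(4-benzyloxy-3-methoxyphenyl)-2-(2-benzyloxy-3-methoxy-5-methoxycarbonylphenyl)-3-hydroxypropanoyl]-1,3-oxazolidin-2-one | COc1cc([C@@H](O)[C@H](C(=O)N2C(=O)OC[C@@H]2Cc2ccccc2)c2cc(C(=O)OC)cc(OC)c2OCc2ccccc2)ccc1OCc1ccccc1 | intermediate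
38 | methyl 4-benzyloxy-3-[(1S,2S)-1-(4-benzyloxy-3-methoxyphenyl)-1,3-dihydroxypropan-2-yl]-5-methoxybenzoate | COc1cc([C@@H](O)[C@H](CO)c2cc(C(=O)OC)cc(OC)c2OCc2ccccc2)ccc1OCc1ccccc1 | intermediate
39 | methyl 4-benzyloxy-3-[(1S,2S)-1-(4-benzyloxy-3-methoxyphenyl)-1,3-bis(TBS-oxy)propan-2-yl]-5-methoxybenzoate | COc1cc([C@@H](O[Si](C)(C)C(C)(C)C)[C@H](CO[Si](C)(C)C(C)(C)C)c2cc(C(=O)OC)cc(OC)c2OCc2ccccc2)ccc1OCc1ccccc1 | intermediate
40 | {4-benzyloxy-3-[(1S,2S)-1-(4-benzyloxy-3-methoxyphenyl)-1,3-bis(TBS-oxy)propan-2-yl]-5-methoxyphenyl}methanol | COc1cc([C@@H](O[Si](C)(C)C(C)(C)C)[C@H](CO[Si](C)(C)C(C)(C)C)c2cc(CO)cc(OC)c2OCc2ccccc2)ccc1OCc1ccccc1 | intermediate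
41 | 4-benzyloxy-3-[(1S,2S)-1-(4-benzyloxy-3-methoxyphenyl)-1,3-bis(TBS-oxy)propan-2-yl]-5-methoxybenzyl bromide | COc1cc([C@@H](O[Si](C)(C)C(C)(C)C)[C@H](CO[Si](C)(C)C(C)(C)C)c2cc(CBr)cc(OC)c2OCc2ccccc2)ccc1OCc1ccccc1 | intermediate
42 | lithium enolate of 26 (not isolated) | [Li+].[O-]C1=C[C@H](Cc2cc(OC)c3c(c2)[C@@H](CO[Si](c2ccccc2)(c2ccccc2)C(C)(C)C)[C@H](c2ccc(OCc4ccccc4)c(OC)c2)O3)CO1 | intermediate
43 | (3S,4S)-3-{4-benzyloxy-3-[(1S,2S)-1-(4-benzyloxy-3-methoxyphenyl)-1,3-bis(TBS-oxy)propan-2-yl]-5-methoxybenzyl}-4-(ArF-methyl)oxolan-2-one | COc1cc([C@@H](O[Si](C)(C)C(C)(C)C)[C@H](CO[Si](C)(C)C(C)(C)C)c2cc(C[C@@H]3C(=O)OC[C@H]3Cc3cc(OC)c4c(c3)[C@@H](CO[Si](c3ccccc3)(c3ccccc3)C(C)(C)C)[C@H](c3ccc(OCc5ccccc5)c(OC)c3)O4)cc(OC)c2OCc2ccccc2)ccc1OCc1ccccc1 | intermediate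
44 | (3S,4S)-3-{4-benzyloxy-3-[(1S,2S)-1-(4-benzyloxy-3-methoxyphenyl)-1,3-dihydroxypropan-2-yl]-5-methoxybenzyl}-4-{[(2R,3S)-2-(4-benzyloxy-3-methoxyphenyl)-3-(hydroxymethyl)-7-methoxy-2,3-dihydro-1-benzofuran-5-yl]methyl}oxolan-2-one | COc1cc([C@@H](O)[C@H](CO)c2cc(C[C@@H]3C(=O)OC[C@H]3Cc3cc(OC)c4c(c3)[C@@H](CO)[C@H](c3ccc(OCc5ccccc5)c(OC)c3)O4)cc(OC)c2OCc2ccccc2)ccc1OCc1ccccc1 | intermediate
45 | CNP0186558.3, (3S,4S)-3-{3-[(1S,2S)-1,3-dihydroxy-1-(4-hydroxy-3-methoxyphenyl)propan-2-yl]-4-hydroxy-5-methoxybenzyl}-4-{[(2R,3S)-2-(4-hydroxy-3-methoxyphenyl)-3-(hydroxymethyl)-7-methoxy-2,3-dihydro-1-benzofuran-5-yl]methyl}oxolan-2-one | COc1cc([C@@H](O)[C@H](CO)c2cc(C[C@@H]3C(=O)OC[C@H]3Cc3cc(OC)c4c(c3)[C@@H](CO)[C@H](c3ccc(O)c(OC)c3)O4)cc(OC)c2O)ccc1O | target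

**Step count**
Total: 28 steps. Longest linear sequence: 18 steps (steps 1–11, 13–16, 26–28, from 1 to 45).

**Steps most likely to fail**

1. Step 7. The very electron-rich benzylic C–H may react through an early, hydride-transfer-like transition state with eroded enantioselectivity, the carbene may dimerise, and the base epimerisation may open the furan by retro-oxa-Michael elimination and scramble C2 on reclosure. The fallback forms the furan O1–C2 bond instead of C2–C3; it sets out from 38 and comes back at 15. Diol 38 already holds the future C3 in the right configuration. Selective silylation of its primary hydroxyl (TBDPSCl, imidazole, CH2Cl2, 0 °C) gives the mono-silyl ether F1. Hydrogenolysis of both benzyl ethers (H2, Pd/C, EtOAc) gives the bis-phenol F2. Mitsunobu cyclisation (PPh3, diisopropyl azodicarboxylate, THF) lets the ring-B phenol displace the activated benzylic hydroxyl with inversion and gives the trans-dihydrobenzofuran ester F3; a quinone methide pathway through the free para-phenol would also close trans because C3 is fixed. Benzylation of the remaining phenol (BnBr, K2CO3, DMF) gives the benzyl ether F4, and i-Bu2AlH reduction of the C5 ester gives 15.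

2. Step 21. The hindered ortho-substituted arylacetyl imide and the electron-rich aldehyde may give low conversion, poor anti/syn or facial selectivity, or retro-aldol before the aldolate is silylated. The fallback sets the two centres by syn hydroboration of a geometrically defined alkene; it sets out from 32 and comes back at 39. Perkin condensation of 32 with 35 (Ac2O, Et3N, 110 °C) gives the (E)-2,3-diarylacrylic acid F5, in which the two aryl groups are cis. Ethyl chloroformate and N-methylmorpholine give the mixed carbonic anhydride F6, which NaBH4 reduces in the same flask to the allylic alcohol F7 without touching the methyl benzoate. TBSCl and imidazole give the silyl ether F8. Monoisopinocampheylborane from (−)-α-pinene adds hydrogen and boron syn, boron at the carbon bearing the 4-benzyloxy-3-methoxyphenyl ring, to give the borane F9, and NaBO3 oxidation with retention gives the alcohol F10. Syn addition to the (E)-alkene can only give the (1S*,2S*) relative configuration, and the reagent antipode selects the enantiomer. TBSOTf and 2,6-lutidine then give 39.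

3. Step 28. Over-reduction is the risk: hydrogenolysis of the benzylic C2–O1 bond of the dihydrobenzofuran or of the free benzylic hydroxyl may compete with removal of the three benzyl ethers. The fallback reverses the order of unmasking; it sets out from 43 and comes back at 45. Hydrogenolysis of fully silylated 43 (H2, Pd/C, EtOAc) is run while the carbinol is still a silyl ether and the bulky C3 silyloxymethyl group screens the furan C2–O bond, and gives the tris-phenol F11. HF·pyridine in THF/pyridine then removes the three silyl groups and gives 45.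

Further compounds
F1 | step 7 | methyl 4-benzyloxy-3-[(1S,2S)-1-(4-benzyloxy-3-methoxyphenyl)-3-(TBDPS-oxy)-1-hydroxypropan-2-yl]-5-methoxybenzoate | COc1cc([C@@H](O)[C@H](CO[Si](c2ccccc2)(c2ccccc2)C(C)(C)C)c2cc(C(=O)OC)cc(OC)c2OCc2ccccc2)ccc1OCc1ccccc1
F2 | step 7 | methyl 4-hydroxy-3-[(1S,2S)-3-(TBDPS-oxy)-1-hydroxy-1-(4-hydroxy-3-methoxyphenyl)propan-2-yl]-5-methoxybenzoate | COc1cc([C@@H](O)[C@H](CO[Si](c2ccccc2)(c2ccccc2)C(C)(C)C)c2cc(C(=O)OC)cc(OC)c2O)ccc1O
F3 | step 7 | methyl (2R,3S)-3-[(TBDPS-oxy)methyl]-2-(4-hydroxy-3-methoxyphenyl)-7-methoxy-2,3-dihydro-1-benzofuran-5-carboxylate | COC(=O)c1cc(OC)c2c(c1)[C@@H](CO[Si](c1ccccc1)(c1ccccc1)C(C)(C)C)[C@H](c1ccc(O)c(OC)c1)O2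
F4 | step 7 | methyl (2R,3S)-2-(4-benzyloxy-3-methoxyphenyl)-3-[(TBDPS-oxy)methyl]-7-methoxy-2,3-dihydro-1-benzofuran-5-carboxylate | COC(=O)c1cc(OC)c2c(c1)[C@@H](CO[Si](c1ccccc1)(c1ccccc1)C(C)(C)C)[C@H](c1ccc(OCc3ccccc3)c(OC)c1)O2
F5 | step 21 | (E)-3-(4-benzyloxy-3-methoxyphenyl)-2-[2-benzyloxy-3-methoxy-5-(methoxycarbonyl)phenyl]prop-2-enoic acid | OC(=O)/C(=C/c1ccc(OCc2ccccc2)c(OC)c1)c1cc(C(=O)OC)cc(OC)c1OCc1ccccc1
F6 | step 21 | mixed anhydride of F5 with ethyl hydrogen carbonate | CCOC(=O)OC(=O)/C(=C/c1ccc(OCc2ccccc2)c(OC)c1)c1cc(C(=O)OC)cc(OC)c1OCc1ccccc1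
F7 | step 21 | methyl 4-benzyloxy-3-[(E)-1-(4-benzyloxy-3-methoxyphenyl)-3-hydroxyprop-1-en-2-yl]-5-methoxybenzoate | OC/C(=C/c1ccc(OCc2ccccc2)c(OC)c1)c1cc(C(=O)OC)cc(OC)c1OCc1ccccc1
F8 | step 21 | TBS ether of F7 | CC(C)(C)[Si](C)(C)OC/C(=C/c1ccc(OCc2ccccc2)c(OC)c1)c1cc(C(=O)OC)cc(OC)c1OCc1ccccc1
F9 | step 21 | [(1S,2S)-1-(4-benzyloxy-3-methoxyphenyl)-2-(2-benzyloxy-3-methoxy-5-methoxycarbonylphenyl)-3-(TBS-oxy)propyl](isopinocampheyl)borane | C[C@@H]1[C@@H](B[C@H](c3ccc(OCc4ccccc4)c(OC)c3)[C@H](CO[Si](C)(C)C(C)(C)C)c3cc(C(=O)OC)cc(OC)c3OCc3ccccc3)C[C@H]2C[C@@H]1C2(C)C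
F10 | step 21 | methyl 4-benzyloxy-3-[(1S,2S)-1-(4-benzyloxy-3-methoxyphenyl)-1-hydroxy-3-(TBS-oxy)propan-2-yl]-5-methoxybenzoate | COc1cc([C@@H](O)[C@H](CO[Si](C)(C)C(C)(C)C)c2cc(C(=O)OC)cc(OC)c2OCc2ccccc2)ccc1OCc1ccccc1
F11 | step 28 | (3S,4S)-3-{4-hydroxy-3-[(1S,2S)-1-(4-hydroxy-3-methoxyphenyl)-1,3-bis(TBS-oxy)propan-2-yl]-5-methoxybenzyl}-4-{[(2R,3S)-2-(4-hydroxy-3-methoxyphenyl)-3-[(TBDPS-oxy)methyl]-7-methoxy-2,3-dihydro-1-benzofuran-5-yl]methyl}oxolan-2-one | COc1cc([C@@H](O[Si](C)(C)C(C)(C)C)[C@H](CO[Si](C)(C)C(C)(C)C)c2cc(C[C@@H]3C(=O)OC[C@H]3Cc3cc(OC)c4c(c3)[C@@H](CO[Si](c3ccccc3)(c3ccccc3)C(C)(C)C)[C@H](c3ccc(O)c(OC)c3)O4)cc(OC)c2O)ccc1O
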